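**Plan**

1. Retrosynthesis: the two O–CH3 bonds are cut last, then both diaryl ether C–O bonds of the 18-membered ring. One runs from the para-phenol oxygen of one bibenzyl to the carbon ortho to oxygen on the para-oxygenated ring of the other; the second runs from the meta-phenol oxygen to the carbon para to oxygen (ortho to the CH2CH2 bridge) on the other's meta-oxygenated ring.
2. Enabling feature: both ether oxygens are the two phenol oxygens of a single lunularin unit (3,4'-dihydroxybibenzyl), and the two carbons they bind in the second lunularin unit are its most nucleophilic C–H sites. That second unit can therefore be raised beforehand to the aryl iodide/aryl bromide oxidation level, so the two lunularin skeletons meet as bis-O-nucleophile and bis-C-electrophile.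
3. Each bibenzyl is cut at its central CH2–CH2 bond (Wittig olefination, then saturation).
4. Forward: two short Wittig sequences give the iodo-bromo dimethyl ether and the mono-silylated lunularin. One flask then joins the chain at C–I and closes the only new ring (18-membered) at C–Br, and BBr3 frees the phenols.
5. Stereochemistry: the target has no stereogenic element, so nothing has to be set or preserved.

Key step: step 8

Assumption: the target SMILES carries no stereodescriptor and the ether-linked 18-membered ring is taken as conformationally mobile, so the "single enantiomer" is defined by constitution alone.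

**Route**

Step 1
Reactants: 1 3-bromo-4-methoxybenzaldehyde; 2 (3-methoxybenzyl)triphenylphosphonium chloride
Product: 4 2-bromo-1-methoxy-4-[2-(3-methoxyphenyl)ethenyl]benzene (E/Z mixture), via phosphorus ylide 3 (not isolated)
Conditions: KOtBu, THF, 0 °C; then 1, 0 °C → rt
Reagents that add atoms: none
Why: Wittig olefination of an aryl aldehyde with a semi-stabilised benzylic ylide is dependable, the E/Z mixture is irrelevant because the double bond is saturated next, and the aryl bromide and methyl ethers are inert to the base.

Step 2
Reactants: 4 2-bromo-1-methoxy-4-[2-(3-methoxyphenyl)ethenyl]benzene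
Product: 5 2-bromo-1-methoxy-4-[2-(3-methoxyphenyl)ethyl]benzene
Conditions: TsNHNH2, NaOAc, DME/H2O, reflux
Reagents that add atoms: none
Why: Diimide reduction delivers H2 to the C=C bond by concerted syn transfer and, unlike hydrogenation over palladium, cannot cleave the aryl C–Br bond.

Step 3
Reactants: 5 2-bromo-1-methoxy-4-[2-(3-methoxyphenyl)ethyl]benzene
Product: 6 2-bromo-4-[2-(2-iodo-5-methoxyphenyl)ethyl]-1-methoxybenzene
Conditions: NIS, TFA (cat.), MeCN, rt, dark
Reagents that add atoms: N-iodosuccinimide, O=C1CCC(=O)N1I
Why: Electrophilic aromatic iodination should go to the most electron-rich accessible carbon, para to methoxy on the 3-alkylanisole ring (the carbon that must later carry the ether oxygen), while the other ring is para-blocked and deactivated by bromine.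

Step 4
Reactants: 7 4-hydroxybenzaldehyde
Product: 8 4-{[tri(propan-2-yl)silyl]oxy}benzaldehyde
Conditions: TIPSCl, imidazole, DMF, rt
Reagents that add atoms: triisopropylsilyl chloride, CC(C)[Si](Cl)(C(C)C)C(C)C
Why: Imidazole-promoted O-silylation of a phenol is routine, and the bulky TIPS ether is chosen because it resists carbonate bases and ylides but falls to fluoride.

Step 5
Reactants: 9 1-(benzyloxy)-3-(bromomethyl)benzene (3-benzyloxybenzyl bromide)
Product: 10 [3-(benzyloxy)benzyl]triphenylphosphonium bromide
Conditions: PPh3, toluene, reflux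
Reagents that add atoms: triphenylphosphine, c1ccc(cc1)P(c1ccccc1)c1ccccc1
Why: SN2 quaternisation of triphenylphosphine by a benzylic bromide gives the salt, which should precipitate from toluene.

Step 6
Reactants: 10 [3-(benzyloxy)benzyl]triphenylphosphonium bromide; 8 4-{[tri(propan-2-yl)silyl]oxy}benzaldehyde
Product: 12 {4-[2-(3-(benzyloxy)phenyl)ethenyl]phenoxy}tri(propan-2-yl)silane (E/Z mixture), via phosphorus ylide 11 (not isolated)
Conditions: NaHMDS, THF, 0 °C; then 8, 0 °C → rt
Reagents that add atoms: none
Why: Wittig olefination with a non-nucleophilic amide base leaves the aryl TIPS ether and the benzyl ether untouched, and the alkene geometry is again of no consequence.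

Step 7
Reactants: 12 {4-[2-(3-(benzyloxy)phenyl)ethenyl]phenoxy}tri(propan-2-yl)silane
Product: 13 3-[2-(4-{[tri(propan-2-yl)silyl]oxy}phenyl)ethyl]phenol (lunularin with the para-phenol oxygen silylated and the meta-phenol free)
Conditions: H2 (1 atm), 10% Pd/C, EtOAc/EtOH, rt
Reagents that add atoms: none
Why: Heterogeneous catalytic hydrogenation saturates the stilbene and hydrogenolyses the benzyl ether in one operation while the silyl ether survives, so only the meta-phenol is left free.

Step 8
Reactants: 6 2-bromo-4-[2-(2-iodo-5-methoxyphenyl)ethyl]-1-methoxybenzene; 13 3-[2-(4-{[tri(propan-2-yl)silyl]oxy}phenyl)ethyl]phenol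
Product: 16 di-O-methyldihydroptychantol A (the target macrocycle with both phenols as methyl ethers), via open-chain silyl ether 14 (not isolated), via open-chain phenol 15 (not isolated)
Conditions: 6 : 13 = 1 : 1, CuI (10 mol%), Me2NCH2CO2H·HCl (30 mol%), Cs2CO3, dioxane, 90 °C; then slow addition to CsF, CuI (1 equiv), Me2NCH2CO2H·HCl, Cs2CO3, DMF, 110 °C (final ca. 3 mM)
Reagents that add atoms: none
Why: This is a ligand-accelerated Ullmann diaryl ether synthesis run twice in one flask: the copper(I) phenoxide of the free meta-phenol of 13 adds to the C–I bond of 6 and reductive elimination gives 14, then fluoride strips the TIPS group and the caesium para-phenoxide 15 is O-arylated at the remaining C–Br bond by the same Cu(I)/Cu(III) cycle. The closest known reactions are the CuI/N,N-dimethylglycine coupling of aryl iodides and bromides with phenols and the intramolecular Ullmann etherifications that close diaryl ether cyclophanes from a 4-hydroxyphenyl end and a 3-bromo-4-methoxyphenyl end. The single new ring, the 18-membered bis(bibenzyl) macrocycle, is closed by this second, intramolecular C–O bond formation under pseudo-high dilution, the two flexible CH2CH2 bridges letting the phenoxide reach the bromide without strain. No stereocentre is created. The step needs the right oxygen/carbon pairing and ring closure over oligomerisation: pairing is secured because only one oxygen of 13 is free in the first stage and C–I reacts well before the electron-rich ortho-methoxy C–Br bond, so the second oxygen meets the only halide left. Oligomers are held back by unmasking the phenoxide slowly into a hot dilute solution.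

Step 9
Reactants: 16 di-O-methyldihydroptychantol A
Product: 18 dihydroptychantol A, via bis(dibromoboryl) ether 17 (not isolated)
Conditions: BBr3, CH2Cl2, −78 °C → rt; then H2O
Reagents that add atoms: none
Why: Lewis-acid O-demethylation with BBr3 cleaves aryl methyl ethers by bromide attack on the methyl group of the boron-complexed ether, while the two diaryl ether bonds, which have no sp3 C–O carbon, should stay intact.

**Compound list**

1 | 3-bromo-4-methoxybenzaldehyde | COc1ccc(C=O)cc1Br | starting material
2 | (3-methoxybenzyl)triphenylphosphonium chloride | COc1cccc(C[P+](c2ccccc2)(c2ccccc2)c2ccccc2)c1.[Cl-] | starting material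
3 | (3-methoxybenzylidene)triphenylphosphorane | COc1cccc(C=P(c2ccccc2)(c2ccccc2)c2ccccc2)c1 | intermediate (not isolated)
4 | 2-bromo-1-methoxy-4-[2-(3-methoxyphenyl)ethenyl]benzene, E/Z mixture | COc1cccc(C=Cc2ccc(OC)c(Br)c2)c1 | intermediate
5 | 2-bromo-1-methoxy-4-[2-(3-methoxyphenyl)ethyl]benzene | COc1cccc(CCc2ccc(OC)c(Br)c2)c1 | intermediate
6 | 2-bromo-4-[2-(2-iodo-5-methoxyphenyl)ethyl]-1-methoxybenzene | COc1ccc(I)c(CCc2ccc(OC)c(Br)c2)c1 | intermediate
7 | 4-hydroxybenzaldehyde | O=Cc1ccc(O)cc1 | starting material
8 | 4-{[tri(propan-2-yl)silyl]oxy}benzaldehyde | CC(C)[Si](Oc1ccc(C=O)cc1)(C(C)C)C(C)C | intermediate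
9 | 1-(benzyloxy)-3-(bromomethyl)benzene | BrCc1cccc(OCc2ccccc2)c1 | starting material
10 | [3-(benzyloxy)benzyl]triphenylphosphonium bromide | [Br-].c1ccc(COc2cccc(C[P+](c3ccccc3)(c3ccccc3)c3ccccc3)c2)cc1 | intermediate
11 | [3-(benzyloxy)benzylidene]triphenylphosphorane | c1ccc(COc2cccc(C=P(c3ccccc3)(c3ccccc3)c3ccccc3)c2)cc1 | intermediate (not isolated)
12 | {4-[2-(3-(benzyloxy)phenyl)ethenyl]phenoxy}tri(propan-2-yl)silane, E/Z mixture | CC(C)[Si](Oc1ccc(C=Cc2cccc(OCc3ccccc3)c2)cc1)(C(C)C)C(C)C | intermediate
13 | 3-[2-(4-{[tri(propan-2-yl)silyl]oxy}phenyl)ethyl]phenol | CC(C)[Si](Oc1ccc(CCc2cccc(O)c2)cc1)(C(C)C)C(C)C | intermediate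
14 | (4-{2-[3-({2-[2-(3-bromo-4-methoxyphenyl)ethyl]-4-methoxyphenyl}oxy)phenyl]ethyl}phenoxy)tri(propan-2-yl)silane | COc1ccc(Oc2cccc(CCc3ccc(O[Si](C(C)C)(C(C)C)C(C)C)cc3)c2)c(CCc2ccc(OC)c(Br)c2)c1 | intermediate (not isolated)
15 | 4-{2-[3-({2-[2-(3-bromo-4-methoxyphenyl)ethyl]-4-methoxyphenyl}oxy)phenyl]ethyl}phenol (present as its caesium salt) | COc1ccc(Oc2cccc(CCc3ccc(O)cc3)c2)c(CCc2ccc(OC)c(Br)c2)c1 | intermediate (not isolated)
16 | di-O-methyldihydroptychantol A | COc1ccc2c(c1)CCc1ccc(OC)c(c1)Oc1ccc(cc1)CCc1cccc(c1)O2 | intermediate
17 | bis(dibromoboryl) ether of dihydroptychantol A (simplest form of the aryl borate) | BrB(Br)Oc1ccc2c(c1)CCc1ccc(OB(Br)Br)c(c1)Oc1ccc(cc1)CCc1cccc(c1)O2 | intermediate (not isolated)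
18 | dihydroptychantol A | Oc1ccc2c(c1)CCc1ccc(O)c(c1)Oc1ccc(cc1)CCc1cccc(c1)O2 | target

**Step count**

Total: 9 steps. Longest linear sequence: 5 steps (steps 1, 2, 3, 8, 9, or equally steps 5, 6, 7, 8, 9).

**Steps most likely to fail**

Step 8. In the ring-closing stage, intermolecular O-arylation and reductive loss of bromine may outrun the intramolecular etherification at the electron-rich, ortho-substituted C–Br bond. Early loss of the silyl group in the first stage would also blur the oxygen/carbon pairing. The fallback closes the same C–O bond at room temperature from a boronic acid. It sets out from open-chain silyl ether 14, isolated by stopping after the first stage. Bromine–lithium exchange (n-BuLi, THF, −78 °C), trapping with B(OiPr)3 and mild acidic work-up should give [2-methoxy-5-(2-{5-methoxy-2-[3-(2-{4-[(triisopropylsilyl)oxy]phenyl}ethyl)phenoxy]phenyl}ethyl)phenyl]boronic acid F1. TBAF buffered with AcOH (THF, 0 °C) then frees the para-phenol to give the hydroxy boronic acid F2. An intramolecular Chan–Lam coupling (Cu(OAc)2, pyridine, Et3N, 4 Å MS, CH2Cl2, air, rt, ca. 2 mM) closes the macrocycle and comes back to the route at 16.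

Step 2. Diimide may disproportionate faster than it saturates the conjugated, electron-rich stilbene, leaving alkene that is hard to separate, and a switch to catalytic hydrogenation would risk hydrogenolysis of the C–Br bond. The fallback avoids the alkene altogether and sets out from aldehyde 1. Methylenation (MePPh3Br, KOtBu, THF) should give 2-bromo-4-ethenyl-1-methoxybenzene F3. Hydroboration with 9-BBN (THF, rt) gives 9-[2-(3-bromo-4-methoxyphenyl)ethyl]-9-borabicyclo[3.3.1]nonane F4, used without isolation. A B-alkyl Suzuki–Miyaura coupling with 3-iodoanisole (PdCl2(dppf), aq. K3PO4, THF/DMF, rt), in which oxidative addition to C–I outpaces that to the ortho-methoxy C–Br bond, forms the CH2–CH2 bridge directly and comes back to the route at 5.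

Step 3. Iodination may lose regiocontrol (attack ortho to methoxy and para to the bridge, or double iodination), giving isomers that are hard to separate. The fallback brings the iodine in with a building block and joins aldehyde 1 at the olefination. Commercial 2-iodo-5-methoxybenzaldehyde is reduced (NaBH4, MeOH, 0 °C) to (2-iodo-5-methoxyphenyl)methanol F5. PPh3·HBr (MeCN, reflux) converts this into (2-iodo-5-methoxybenzyl)triphenylphosphonium bromide F6. Deprotonation (KOtBu, THF, 0 °C) gives (2-iodo-5-methoxybenzylidene)triphenylphosphorane F7, which condenses with 1 to 2-bromo-4-[2-(2-iodo-5-methoxyphenyl)ethenyl]-1-methoxybenzene F8 (E/Z mixture). Diimide reduction under the conditions of step 2 comes back to the route at 6, bypassing 4 and 5.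

**Further compounds**

F1 | step 8 | [2-methoxy-5-(2-{5-methoxy-2-[3-(2-{4-[(triisopropylsilyl)oxy]phenyl}ethyl)phenoxy]phenyl}ethyl)phenyl]boronic acid | COc1ccc(Oc2cccc(CCc3ccc(O[Si](C(C)C)(C(C)C)C(C)C)cc3)c2)c(CCc2ccc(OC)c(B(O)O)c2)c1
F2 | step 8 | [5-(2-{2-[3-(2-(4-hydroxyphenyl)ethyl)phenoxy]-5-methoxyphenyl}ethyl)-2-methoxyphenyl]boronic acid | COc1ccc(Oc2cccc(CCc3ccc(O)cc3)c2)c(CCc2ccc(OC)c(B(O)O)c2)c1
F3 | step 2 | 2-bromo-4-ethenyl-1-methoxybenzene | COc1ccc(C=C)cc1Br
F4 | step 2 | 9-[2-(3-bromo-4-methoxyphenyl)ethyl]-9-borabicyclo[3.3.1]nonane | COc1ccc(CCB2C3CCCC2CCC3)cc1Br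
F5 | step 3 | (2-iodo-5-methoxyphenyl)methanol | COc1ccc(I)c(CO)c1
F6 | step 3 | (2-iodo-5-methoxybenzyl)triphenylphosphonium bromide | COc1ccc(I)c(C[P+](c2ccccc2)(c2ccccc2)c2ccccc2)c1.[Br-]
F7 | step 3 | (2-iodo-5-methoxybenzylidene)triphenylphosphorane | COc1ccc(I)c(C=P(c2ccccc2)(c2ccccc2)c2ccccc2)c1
F8 | step 3 | 2-bromo-4-[2-(2-iodo-5-methoxyphenyl)ethenyl]-1-methoxybenzene, E/Z mixture | COc1ccc(I)c(C=Cc2ccc(OC)c(Br)c2)c1
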